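I followed the missing substrate.

| flask | substrate | reagent | temperature | remark | time |
|---|---|---|---|---|---|
| larch | 0.80 M | 0.48 M | 92 °C | run made earlier |  |
| oak | 0.80 M | 1.9 M | 120 °C | run made earlier |  |
| Monday's | 0.80 M | 0.960 M | 105 °C |  | 20 min |
| Sunday's | 0.80 M | 0.960 M | 80 °C |  | 20 min |
| Wednesday's | 0.80 M | 0.960 M |  | at 130 °C until 4.0 min, from then on at 80 °C | 20 min |
| Friday's | 0.80 M | 0.960 M | 130 °C |  | 20 min |

| run | time / min | product / % | substrate / % |
|---|---|---|---|
| larch | 6.00 | 28.2 | 16.8 |
| larch | 12.0 | 34.3 | 11.6 |
| larch | 20.0 | 39.8 | 5.6 |
| larch | 25.0 | 41.7 | 6.3 |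
| oak | 0.500 | 69.7 | 12.0 |
| oak | 1.00 | 82.1 | 3.3 |
| oak | 2.50 | 85.0 | 0 |
| oak | 6.00 | 86.8 | 0 |

(readings scatter by 1 percentage point)

1. the flask with the highest amount of product, in percent of the substrate charged ("all alike" if they lie within 1.5 percentage points) (Monday's / Sunday's / Wednesday's / Friday's / all alike)
2. final product, as a percentage of the substrate charged, in Monday's
3. final product, as a percentage of the substrate charged, in Sunday's
4. final product, as a percentage of the substrate charged, in Wednesday's
5. final product, as a percentage of the substrate charged, in Friday's



In each earlier run part of the charged substrate appeared neither as substrate nor as product. So I set product against that missing part at the last reading, a branching ratio ρ (a selectivity factor in ratio form), read with the scatter of the readings: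

ρL = 0.802 (larch), ρO = 6.58 (oak)

Oak had the larger reagent charge and the higher ratio. I supposed a power law and defined the reagent exponent n, the slope of ln ρ against the ln of the reagent charge between these two runs:

n = 1.53

Carried from larch to Monday's charge, this gave:

ρ = 2.31

A flask that has used up its substrate holds a product share P = ρ/(1+ρ):

P = 69.8%

The weak link was n, since oak was hotter as well, so the slope holds temperature too. But Monday's stands near the middle of that line: its 0.960 M against a geometric mean of 0.955 M, its 105 °C between 92 °C and 120 °C. So I reforged the step as a geometric mean, which needs no split between the two settings if ln ρ runs straight in both: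

ρ = 2.30, P = 69.7%

I committed to that for Monday's. The two runs did not separate temperature, so I ranked none of the other flasks.

The forecast named Friday's, with 65% for Monday's, 46% for Sunday's, 76% for Wednesday's and 76% for Friday's. Its ground was: “So heat favours product.” My Monday's number, 69.7%, stood higher.

The flasks gave 73.7% in Monday's, 63.1% in Sunday's, 64.9% in Wednesday's and 65.4% in Friday's, so Monday's held the most.

    substrate ⇌ dormant form (K = 2.80, k = 0.0440 /s, Ea = 85.0 kJ/mol, ΔH = −45.0 kJ/mol)
    substrate + reagent → product, rate k2*[substrate]*[reagent]^1.5 (k = 0.00830 /M^1.5/s, Ea = 47.0 kJ/mol)
    2 substrate → homo dimer (k = 0.00360 /M/s, Ea = 58.0 kJ/mol)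
    (constants at 80 °C)

Monday's own ratio after 20.0 min, with its 0.369% substrate set aside as in the runs, came to 2.84 against my 2.30. The neighbour of Monday's, charged with 0.24 M of reagent (0.300 equiv), takes the same n, carried from larch: ρ = 0.278. With 5.20% substrate and 5.30% dormant form still standing after 20.0 min, that gives 19.5% product. The neighbour held 20.2% of product and, in percent of the substrate charged, 69.2% as homo dimer, with 33% of its reagent still there.

The earlier runs and the new flask stem from a simulated flask with made-up constants; noise was put on by code.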